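The number I carried through this flask was 1.41, the load root: the square root of the ratio of two charges of Q, which is the factor on the rate at a fixed conversion while the working catalyst is still being born.

| flask | J | L | G | Q | remark |
|---|---|---|---|---|---|
| dawn | 0.012 M | 0.012 M | 0.012 M | 0.60 mM | run made earlier |
| autumn | 0.012 M | 0.012 M | 0.027 M | 0.60 mM | run made earlier |
| winter | 0.012 M | 0.012 M | 0.018 M | 0.30 mM | run made earlier |
| flask | 0.012 M | 0.012 M | 0.0180 M | 0.60 mM |  |

| run | time / min | E / % |
|---|---|---|
| dawn | 1.00 | 0 |
| dawn | 2.00 | 0 |
| dawn | 5.00 | 0 |
| dawn | 12.0 | 0.7 |
| autumn | 3.00 | 0.6 |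
| autumn | 6.00 | 0.5 |
| autumn | 10.0 | 2.6 |
| autumn | 12.0 | 3.8 |
| winter | 1.00 | 0.6 |
| winter | 2.00 | 0 |
| winter | 5.00 | 0.2 |
| winter | 12.0 | 0.6 |

(standard deviation of a reading: 0.3 percentage points)

- factor on the rate of making E when 30 % of the J and L together are converted if Q is charged twice over
- factor on the rate when 30 % of the J and L together are converted if Q is charged at 6.0 mM instead

- D is single-handed; J and L are mirror images of each other, charged as a racemate, each of them at the stated concentration

In the opening minutes the autumn run shows the pattern. E went from 2.6 % at 10.0 min to 3.8 % at 12.0 min, a reading of 1.46 against 1.44 for the square of time, so the rate was still growing with time. I took this as an induction period, with D forming steadily from Q. At 12.0 min the autumn run read 5.43 times the dawn run, against 5.06 for the square of cG, so I let G act twice: it makes D and it is the reagent.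

On this ramp E grows with cQ and the square of time. A fixed conversion therefore arrives sooner by the load root, and the D present then is larger by that same root.

For the middle, I scaled the autumn run to the flask, holding cJ and cG at their charges, which is optimistic, and so reckoned 30 % at about 50.6 min. At 6.0 mM the load root is 3.16, which shortens that time to 16.0 min.

For the far end I reckoned a catalyst wholly turned to D, where the rate at a fixed conversion goes as cQ itself, giving factors of 2 and 10.0. The autumn run ends at 3.8 % of E, below 30 %, so I had to judge how far the flask gets towards that end. Joining the two ends, I committed to a doubling factor just above 1.41 and a factor near 3.16 for 6.0 mM, because by my reckoning the heavier charge reaches 30 % sooner, deeper in the ramp.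

The forecast gave 2.5 and 18, both higher than my reckoning, holding that by then “the catalyst should be largely activated”.

The flask gave 1.52 for doubling, against the load root of 1.41, and 3.20 for 6.0 mM, against 3.16; with that heavier charge, the share of the catalyst that is D at the same conversion is 37.1 %.

G + Q → D + X (k = 0.0230 L mol⁻¹ s⁻¹); J ⇌ L (k = 3.40 × 10⁻⁴ s⁻¹); G + D + L → D + Z (k = 1.10 L² mol⁻² s⁻¹); G + D + J → D + E (k = 33.0 L² mol⁻² s⁻¹) In the flask at 13.5 min, the making of E alone gives J a half-life of 120 min, whereas J and L relax into each other with a half-life of 17.0 min. At 20.0 min the flask holds J at 46.3 % and L at 49.4 % of the J and L together charged.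

The data come from a simulation with constants of no real substance, noise included.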